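**Strategy.** The macrocycle is opened at the CH2–CH2 bond joining rings A and D. Ring D carries its phenolic OH para to its bridge CH2, so that carbon can be unmasked as the exocyclic terminus of a p-quinone methide, while the ring A bridge carbon (para to the ring A diaryl ether oxygen) is carried as an aldehyde. A carbene catalyst inverts the aldehyde into an acyl anion equivalent that adds 1,6 to the quinone methide, forging the bridge C–C bond and the 20-membered ring in one operation. The cyclisation substrate is a linear A–B–C–D chain ending in a ring A benzaldehyde and a ring D 4-hydroxybenzyl p-tolyl sulfone.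

Key step: step 10

Assumption: rings are lettered A (the hydroxy ring bonded through oxygen to ring B), B (meta-linked), C (para-linked) and D (the hydroxy ring bonded through oxygen to ring C). The target has no stereocentre. The Wittig olefin is carried as an E/Z mixture, so its SMILES is written without double-bond geometry.

**Route**

Step 1
Reactants: 1 4-fluoro-3-methoxybenzaldehyde; 2 3-hydroxybenzyl alcohol
Product: 3 4-[3-(hydroxymethyl)phenoxy]-3-methoxybenzaldehyde
Conditions: K2CO3, DMF, 120 °C
Reagents that add atoms: none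
Why: Nucleophilic aromatic substitution (SNAr) should occur because the para-formyl group activates the C–F bond and K2CO3 ionises only the phenol of 2, so the benzylic alcohol is not arylated.

Step 2
Reactants: 3 4-[3-(hydroxymethyl)phenoxy]-3-methoxybenzaldehyde
Product: 4 [3-[4-(1,3-dioxolan-2-yl)-2-methoxyphenoxy]phenyl]methanol
Conditions: HOCH2CH2OH, p-TsOH·H2O (cat.), toluene, reflux, Dean–Stark
Reagents that add atoms: ethylene glycol, OCCO
Why: Acid-catalysed acetalisation with azeotropic removal of water masks the ring A aldehyde as a 1,3-dioxolane, so that it cannot compete with the ring C aldehyde in the later Wittig olefination.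

Step 3
Reactants: 4 [3-[4-(1,3-dioxolan-2-yl)-2-methoxyphenoxy]phenyl]methanol
Product: 5 2-[4-[3-(bromomethyl)phenoxy]-3-methoxyphenyl]-1,3-dioxolane
Conditions: CBr4, PPh3, CH2Cl2, 0 °C to rt
Reagents that add atoms: carbon tetrabromide, BrC(Br)(Br)Br
Why: The Appel reaction turns the primary benzylic alcohol into the bromide under essentially neutral conditions that the dioxolane should tolerate.

Step 4
Reactants: 5 2-[4-[3-(bromomethyl)phenoxy]-3-methoxyphenyl]-1,3-dioxolane
Product: 6 [3-[4-(1,3-dioxolan-2-yl)-2-methoxyphenoxy]benzyl]triphenylphosphonium bromide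
Conditions: PPh3, toluene, reflux
Reagents that add atoms: triphenylphosphine, c1ccc(cc1)P(c1ccccc1)c1ccccc1
Why: SN2 quaternisation of triphenylphosphine by the benzylic bromide gives the Wittig salt, which should precipitate from toluene in the absence of any acid that could open the acetal.

Step 5
Reactants: 7 4-(benzyloxy)-3-hydroxybenzaldehyde
Product: 8 2-(benzyloxy)-5-(hydroxymethyl)phenol
Conditions: NaBH4, MeOH, 0 °C
Reagents that add atoms: none
Why: Borohydride reduction takes the ring D formyl group to the alcohol oxidation level, so that ring C will carry the only aldehyde of the C–D fragment.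

Step 6
Reactants: 8 2-(benzyloxy)-5-(hydroxymethyl)phenol; 9 4-fluorobenzaldehyde
Product: 10 4-[2-(benzyloxy)-5-(hydroxymethyl)phenoxy]benzaldehyde
Conditions: K2CO3, DMF, 110 °C
Reagents that add atoms: none
Why: SNAr of the phenoxide of 8 on the para-formyl-activated fluoroarene forms the ring C–ring D ether, since carbonate does not ionise the benzylic alcohol and the benzyl ether blocks the oxygen para to the CH2OH group.

Step 7
Reactants: 10 4-[2-(benzyloxy)-5-(hydroxymethyl)phenoxy]benzaldehyde
Product: 12 4-[2-(benzyloxy)-5-(tosylmethyl)phenoxy]benzaldehyde, via benzylic bromide 11 (not isolated)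
Conditions: PBr3, CH2Cl2, 0 °C; NaHCO3 wash; then p-TolSO2Na, DMF, rt (crude bromide)
Reagents that add atoms: phosphorus tribromide, BrP(Br)Br (bromine carried only by intermediate 11); sodium p-toluenesulfinate, Cc1ccc(cc1)S(=O)[O-].[Na+]
Why: The electron-rich benzylic alcohol is brominated by PBr3 and the reactive bromide is then S-alkylated by the soft sulfinate anion (SN2) to give the sulfone, the aryl aldehyde being inert to both reagents at these temperatures.

Step 8
Reactants: 6 [3-[4-(1,3-dioxolan-2-yl)-2-methoxyphenoxy]benzyl]triphenylphosphonium bromide; 12 4-[2-(benzyloxy)-5-(tosylmethyl)phenoxy]benzaldehyde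
Product: 13 2-[4-[3-[2-[4-[2-(benzyloxy)-5-(tosylmethyl)phenoxy]phenyl]ethenyl]phenoxy]-3-methoxyphenyl]-1,3-dioxolane (E/Z mixture)
Conditions: K2CO3, 18-crown-6 (cat.), CH2Cl2, reflux
Reagents that add atoms: none
Why: In this Wittig olefination the benzylic phosphonium salt is far more acidic than the benzyl sulfone CH2, so the mild carbonate base should form only the ylide, which condenses with the ring C aldehyde, and the olefin geometry is irrelevant because the alkene is saturated next.

Step 9
Reactants: 13 2-[4-[3-[2-[4-[2-(benzyloxy)-5-(tosylmethyl)phenoxy]phenyl]ethenyl]phenoxy]-3-methoxyphenyl]-1,3-dioxolane (E/Z mixture)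
Product: 15 4-[3-[2-[4-[2-hydroxy-5-(tosylmethyl)phenoxy]phenyl]ethyl]phenoxy]-3-methoxybenzaldehyde (seco aldehyde), via dioxolane phenol 14 (not isolated)
Conditions: H2 (1 atm), 10% Pd/C, EtOAc–THF, rt (no amine); filter; then 1 M HCl, THF, rt
Reagents that add atoms: water, O (carbonyl oxygen of the liberated aldehyde)
Why: Heterogeneous hydrogenation should saturate the stilbene and hydrogenolyse the benzyl ether in one operation, with the benzyl sulfone inert and no base present to trigger sulfinate loss from the freed phenol, and aqueous acid then hydrolyses the dioxolane.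

Step 10
Reactants: 15 4-[3-[2-[4-[2-hydroxy-5-(tosylmethyl)phenoxy]phenyl]ethyl]phenoxy]-3-methoxybenzaldehyde (seco aldehyde)
Product: 17 macrocyclic deoxybenzoin (20-membered ring; C=O on ring A, CH2 on ring D, ring A OMe, ring D OH free), via p-quinone methide 16 (not isolated)
Conditions: 2-(pentafluorophenyl)-6,7-dihydro-5H-pyrrolo[2,1-c][1,2,4]triazol-2-ium tetrafluoroborate (20 mol%), Cs2CO3 (2.5 equiv), 4 Å MS, THF, 40 °C, syringe-pump addition of 15 (final concentration about 2 mM)
Reagents that add atoms: none
Why: Proposed new method: Cs2CO3 ionises the ring D phenol and the phenoxide expels p-toluenesulfinate by 1,6-elimination to give p-quinone methide 16, while the triazolylidene adds to the ring A aldehyde and proton transfer gives the nucleophilic Breslow (hydroxy-enamine) intermediate, whose attack on the exocyclic CH2 of 16 forms the bridge C–C bond, re-aromatises ring D and, on collapse of the adduct, releases the ketone and the carbene. The closest known reaction types are carbene-catalysed 1,6-hydroacylation of stabilised, methylene-substituted p-quinone methides by aldehydes and acyl anion additions to quinone methides released by base from sulfonylmethyl phenols; new here are the unhindered, methylene-unsubstituted p-quinone methide and the macrocyclic closure. The 20-membered ring closes by intramolecular conjugate addition onto the methylene terminus (formally 20-endo-trig), which is geometrically unconstrained at this ring size, and no stereocentre is created. The selectivity required is ring-closing C–C bond formation over oligomerisation, benzoin dimerisation and O- or S-attack on the quinone methide; slow addition keeps both reactive intermediates dilute, and the benzoin, sulfinate and phenoxide adducts form reversibly whereas the C-acylation is irreversible, so material should funnel to the ketone. In the substrate the aldehyde has no enolisable position, the ring A phenol is capped as its methyl ether so that ring D holds the only ionisable phenol, and only attack at the methylene terminus restores aromaticity, which secures the 1,6-regiochemistry.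

Step 11
Reactants: 17 macrocyclic deoxybenzoin
Product: 18 macrocyclic bis(bibenzyl) mono-methyl ether (ring A OMe, ring D OH)
Conditions: Et3SiH, CF3CO2H, CH2Cl2, 0 °C to 40 °C
Reagents that add atoms: none
Why: In this ionic hydrogenation the protonated aryl ketone and then the benzylic cation, both stabilised by the para aryloxy oxygen of ring A, each accept hydride from the silane, which should deoxygenate C=O to CH2 without touching the diaryl ethers or the phenol.

Step 12
Reactants: 18 macrocyclic bis(bibenzyl) mono-methyl ether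
Product: 19 CNP0329842.0 (macrocyclic bis(bibenzyl) diphenol, target)
Conditions: BBr3, CH2Cl2, −78 °C to rt; then H2O
Reagents that add atoms: none
Why: In this Lewis-acid ether cleavage BBr3 coordinates the methoxy oxygen and bromide attacks the methyl carbon (SN2), whereas the diaryl ether bonds offer no sp3 carbon and should survive.

**Compound list**

1 | 4-fluoro-3-methoxybenzaldehyde | COc1cc(C=O)ccc1F | starting material
2 | 3-hydroxybenzyl alcohol | OCc1cccc(O)c1 | starting material
3 | 4-[3-(hydroxymethyl)phenoxy]-3-methoxybenzaldehyde | COc1cc(C=O)ccc1Oc1cccc(CO)c1 | intermediate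
4 | [3-[4-(1,3-dioxolan-2-yl)-2-methoxyphenoxy]phenyl]methanol | COc1cc(C2OCCO2)ccc1Oc1cccc(CO)c1 | intermediate
5 | 2-[4-[3-(bromomethyl)phenoxy]-3-methoxyphenyl]-1,3-dioxolane | COc1cc(C2OCCO2)ccc1Oc1cccc(CBr)c1 | intermediate
6 | [3-[4-(1,3-dioxolan-2-yl)-2-methoxyphenoxy]benzyl]triphenylphosphonium bromide | COc1cc(C2OCCO2)ccc1Oc1cccc(C[P+](c2ccccc2)(c2ccccc2)c2ccccc2)c1.[Br-] | intermediate
7 | 4-(benzyloxy)-3-hydroxybenzaldehyde | O=Cc1ccc(OCc2ccccc2)c(O)c1 | starting material
8 | 2-(benzyloxy)-5-(hydroxymethyl)phenol | OCc1ccc(OCc2ccccc2)c(O)c1 | intermediate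
9 | 4-fluorobenzaldehyde | O=Cc1ccc(F)cc1 | starting material
10 | 4-[2-(benzyloxy)-5-(hydroxymethyl)phenoxy]benzaldehyde | O=Cc1ccc(Oc2cc(CO)ccc2OCc2ccccc2)cc1 | intermediate
11 | 4-[2-(benzyloxy)-5-(bromomethyl)phenoxy]benzaldehyde | O=Cc1ccc(Oc2cc(CBr)ccc2OCc2ccccc2)cc1 | intermediate (not isolated)
12 | 4-[2-(benzyloxy)-5-(tosylmethyl)phenoxy]benzaldehyde | O=Cc1ccc(Oc2cc(CS(=O)(=O)c3ccc(C)cc3)ccc2OCc2ccccc2)cc1 | intermediate
13 | 2-[4-[3-[2-[4-[2-(benzyloxy)-5-(tosylmethyl)phenoxy]phenyl]ethenyl]phenoxy]-3-methoxyphenyl]-1,3-dioxolane, E/Z mixture | COc1cc(C2OCCO2)ccc1Oc1cccc(C=Cc2ccc(Oc3cc(CS(=O)(=O)c4ccc(C)cc4)ccc3OCc3ccccc3)cc2)c1 | intermediate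
14 | 2-[4-[2-[3-[4-(1,3-dioxolan-2-yl)-2-methoxyphenoxy]phenyl]ethyl]phenoxy]-4-(tosylmethyl)phenol | COc1cc(C2OCCO2)ccc1Oc1cccc(CCc2ccc(Oc3cc(CS(=O)(=O)c4ccc(C)cc4)ccc3O)cc2)c1 | intermediate (not isolated)
15 | 4-[3-[2-[4-[2-hydroxy-5-(tosylmethyl)phenoxy]phenyl]ethyl]phenoxy]-3-methoxybenzaldehyde (seco aldehyde, key-step precursor) | COc1cc(C=O)ccc1Oc1cccc(CCc2ccc(Oc3cc(CS(=O)(=O)c4ccc(C)cc4)ccc3O)cc2)c1 | intermediate
16 | 4-[3-[2-[4-[(3-methylidene-6-oxocyclohexa-1,4-dien-1-yl)oxy]phenyl]ethyl]phenoxy]-3-methoxybenzaldehyde (p-quinone methide) | COc1cc(C=O)ccc1Oc1cccc(CCc2ccc(OC3=CC(=C)C=CC3=O)cc2)c1 | intermediate (not isolated)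
17 | macrocyclic deoxybenzoin: 20-membered ring, ketone carbon on ring A, CH2 on ring D, ring A OMe, ring D OH | COc1cc2ccc1Oc1cccc(c1)CCc1ccc(cc1)Oc1cc(ccc1O)CC2=O | intermediate
18 | macrocyclic bis(bibenzyl) mono-methyl ether: ring A OMe, ring D OH | COc1cc2ccc1Oc1cccc(c1)CCc1ccc(cc1)Oc1cc(ccc1O)CC2 | intermediate
19 | CNP0329842.0, macrocyclic bis(bibenzyl) diphenol | Oc1cc2ccc1Oc1cccc(c1)CCc1ccc(cc1)Oc1cc(ccc1O)CC2 | target

**Step count.** 12 steps in total. The longest linear sequence is 9 steps (steps 1–4, then 8–12).

**Steps most likely to fail**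

1. Step 10 (key step). The unhindered quinone methide may oligomerise faster than the ring closes, the carbene may be sequestered by its own 1,6-addition to the quinone methide, aldehydes may pair by benzoin coupling, or the enolisable ketone product may be alkylated by further quinone methide. The fallback makes the same bridge bond by established reductive carbonyl coupling and sets out from 10 together with 6. Wittig olefination (K2CO3, 18-crown-6, CH2Cl2, reflux) should give the stilbene alcohol F1. Diimide reduction (p-toluenesulfonyl hydrazide, NaOAc, aqueous DME, reflux) saturates only the alkene to give the bibenzyl alcohol F2. MnO2 in CH2Cl2 oxidises the benzylic alcohol to the ring D aldehyde F3, and 1 M HCl in THF removes the dioxolane to give the dialdehyde F4. McMurry coupling with low-valent titanium from TiCl4 and Zn (pyridine, THF, reflux, slow addition) should close the ring to the macrocyclic stilbene F5. Hydrogenation over 10% Pd/C then saturates the alkene and removes the benzyl group, and the fallback comes back to the route at 18.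

2. Step 9. Hydrogenolysis may not stop at the benzyl ether. The freed 4-hydroxybenzyl sulfone may lose sulfinate on the catalyst and be reduced to a methyl group, or the acetal may open early so that the aldehyde is reduced. The fallback separates the two jobs and uses no catalytic hydrogen, setting out from 13. Diimide reduction (p-toluenesulfonyl hydrazide, NaOAc, aqueous DME, reflux) should give the saturated benzyl ether acetal F6. 1 M HCl in THF gives the benzyl-protected aldehyde F7. BCl3 with pentamethylbenzene in CH2Cl2 at −78 °C then cleaves the benzyl ether by a Lewis-acid path that leaves aldehyde, methyl ether and sulfone alone, and the fallback comes back to the route at 15.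

3. Step 11. The benzylic cation may be intercepted transannularly by an electron-rich ring (Friedel–Crafts alkylation), or the reduction may stall at the carbinol stage. The fallback avoids cationic intermediates altogether and sets out from 17. Wolff–Kishner reduction under Huang–Minlon conditions (N2H4·H2O, KOH, diethylene glycol, 130 °C then 200 °C) forms the hydrazone F8 in the flask, which loses nitrogen under base, and the fallback comes back to the route at 18.

**Further compounds**

F1 | step 10 | [3-[4-[2-[3-[4-(1,3-dioxolan-2-yl)-2-methoxyphenoxy]phenyl]ethenyl]phenoxy]-4-(benzyloxy)phenyl]methanol, E/Z mixture | COc1cc(C2OCCO2)ccc1Oc1cccc(C=Cc2ccc(Oc3cc(CO)ccc3OCc3ccccc3)cc2)c1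
F2 | step 10 | [3-[4-[2-[3-[4-(1,3-dioxolan-2-yl)-2-methoxyphenoxy]phenyl]ethyl]phenoxy]-4-(benzyloxy)phenyl]methanol | COc1cc(C2OCCO2)ccc1Oc1cccc(CCc2ccc(Oc3cc(CO)ccc3OCc3ccccc3)cc2)c1
F3 | step 10 | 3-[4-[2-[3-[4-(1,3-dioxolan-2-yl)-2-methoxyphenoxy]phenyl]ethyl]phenoxy]-4-(benzyloxy)benzaldehyde | COc1cc(C2OCCO2)ccc1Oc1cccc(CCc2ccc(Oc3cc(C=O)ccc3OCc3ccccc3)cc2)c1
F4 | step 10 | seco dialdehyde: 4-(benzyloxy)-3-[4-[2-[3-(4-formyl-2-methoxyphenoxy)phenyl]ethyl]phenoxy]benzaldehyde | COc1cc(C=O)ccc1Oc1cccc(CCc2ccc(Oc3cc(C=O)ccc3OCc3ccccc3)cc2)c1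
F5 | step 10 | macrocyclic stilbene (ring A OMe, ring D OBn), E/Z mixture | COc1cc2ccc1Oc1cccc(c1)CCc1ccc(cc1)Oc1cc(ccc1OCc1ccccc1)C=C2
F6 | step 9 | 2-[4-[3-[2-[4-[2-(benzyloxy)-5-(tosylmethyl)phenoxy]phenyl]ethyl]phenoxy]-3-methoxyphenyl]-1,3-dioxolane | COc1cc(C2OCCO2)ccc1Oc1cccc(CCc2ccc(Oc3cc(CS(=O)(=O)c4ccc(C)cc4)ccc3OCc3ccccc3)cc2)c1
F7 | step 9 | 4-[3-[2-[4-[2-(benzyloxy)-5-(tosylmethyl)phenoxy]phenyl]ethyl]phenoxy]-3-methoxybenzaldehyde | COc1cc(C=O)ccc1Oc1cccc(CCc2ccc(Oc3cc(CS(=O)(=O)c4ccc(C)cc4)ccc3OCc3ccccc3)cc2)c1
F8 | step 11 | hydrazone of macrocyclic deoxybenzoin 17 | COc1cc2ccc1Oc1cccc(c1)CCc1ccc(cc1)Oc1cc(ccc1O)CC2=NN
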